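## Retrosynthetic overview

1. Target **13** is (5S,8R), i.e. 5,8-cis. It comes from N–O-methylation of 1-hydroxy-4-pyridone **12**, which comes from N-oxidation and PMB removal of tetrahydroquinoline **10**.
2. **10** comes from the new step: enantio- and cis-selective Ru-catalysed hydrogenation of only the benzo ring of the aromatic quinoline **9**, setting C5 and C8 together.
3. **9** comes from B-alkyl Suzuki coupling of 5-bromoquinoline **7** with 5-phenyl-1-pentene **8**.
4. **7** comes from Conrad–Limpach quinolone **6**, made from 5-bromo-2-methoxyaniline **4** and methyl 2-methoxyacetoacetate **3** (from methyl acetoacetate **1**).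
5. Ring order: the benzene ring is bought, the pyridine/pyridone ring is closed in step 4, and the carbocycle is dearomatised last in step 7.

Assumption: the absolute sense of induction of the new hydrogenation cannot be predicted with certainty. The ligand enantiomer that gives (5S,8R) is to be established on the first run; both are equally available.

## Route

**Step 1**
Reactants: **1** methyl acetoacetate
Product: **2** methyl 2-diazo-3-oxobutanoate
Conditions: p-ABSA, Et3N, MeCN, 0 °C → rt
Reagents that add atoms: 4-acetamidobenzenesulfonyl azide (p-ABSA), CC(=O)Nc1ccc(cc1)S(=O)(=O)N=[N+]=[N-]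
Why: Regitz diazo transfer to the doubly activated methylene of a β-keto ester is a standard, high-yielding reaction.

**Step 2**
Reactants: **2** methyl 2-diazo-3-oxobutanoate
Product: **3** methyl 2-methoxy-3-oxobutanoate
Conditions: Rh2(OAc)4 (1 mol%), MeOH (5 equiv), CH2Cl2, 40 °C
Reagents that add atoms: methanol, CO
Why: Rh(II)-carbenoid O–H insertion of an acceptor/acceptor diazo compound into methanol gives the α-methoxy β-keto ester cleanly, without Wolff rearrangement.

**Step 3**
Reactants: **3** methyl 2-methoxy-3-oxobutanoate; **4** 5-bromo-2-methoxyaniline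
Product: **5** methyl (E)-3-[(5-bromo-2-methoxyphenyl)amino]-2-methoxybut-2-enoate (N–H···O=C hydrogen-bonded enamino ester; geometry is inconsequential)
Conditions: TsOH·H2O (5 mol%), cyclohexane, reflux, Dean–Stark
Reagents that add atoms: none
Why: In the first stage of the Conrad–Limpach synthesis, mild acid with water removal condenses the aniline at the ketone rather than the ester to give the β-anilinoacrylate.

**Step 4**
Reactants: **5** enamino ester
Product: **6** 5-bromo-3,8-dimethoxy-2-methylquinolin-4(1H)-one
Conditions: Ph2O, 250 °C, 20 min (added to pre-heated solvent), –MeOH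
Reagents that add atoms: none
Why: Conrad–Limpach thermal cyclisation (imino-ketene formation then 6π-electrocyclisation) can only close at the single free ortho position, so Br ends at C5 and OMe at C8.

**Step 5**
Reactants: **6** quinolone
Product: **7** 5-bromo-3,8-dimethoxy-4-[(4-methoxybenzyl)oxy]-2-methylquinoline
Conditions: PMBCl, Cs2CO3, TBAI (cat.), DMF, 50 °C
Reagents that add atoms: 4-methoxybenzyl chloride, COc1ccc(CCl)cc1
Why: This is O-alkylation of the ambident quinolone anion; N1 is blocked by the 2-Me and the peri 8-OMe, so alkylation goes to O4 and gives the pyridine tautomer needed for later N-oxidation.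

**Step 6**
Reactants: **7** 5-bromoquinoline PMB ether; **8** 5-phenyl-1-pentene
Product: **9** 3,8-dimethoxy-4-[(4-methoxybenzyl)oxy]-2-methyl-5-(5-phenylpentyl)quinoline
Conditions: **8**, 9-BBN, THF, 0 °C → rt; then **7**, Pd(dppf)Cl2 (5 mol%), aq. K3PO4, THF/DMF, 70 °C
Reagents that add atoms: none (9-BBN leaves no atoms)
Why: In this B-alkyl Suzuki–Miyaura coupling, anti-Markovnikov hydroboration gives the primary alkyl-9-BBN, which couples with the aryl bromide; dppf suppresses β-hydride elimination.

**Step 7 (key step)**
Reactants: **9** aromatic quinoline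
Product: **10** (5S,8R)-3,8-dimethoxy-4-[(4-methoxybenzyl)oxy]-2-methyl-5-(5-phenylpentyl)-5,6,7,8-tetrahydroquinoline (5,8-cis)
Conditions: [Ru(η3-methallyl)2(cod)] (5 mol%), PhTRAP (5.5 mol%, enantiomer giving (5S,8R)-**10**), H2 (50 bar), i-PrOH/EtOAc, 80 °C, 24 h
Reagents that add atoms: none (H2 only)
Why: Proposed new method: Ru–H complexes of trans-chelating chiral bisphosphines are known to hydrogenate the carbocycle of simple 8-monosubstituted quinolines enantioselectively through η4-binding of the benzo ring, and here that reactivity is extended to an unexplored substrate class (5,8-disubstituted, 8-alkoxy, fully substituted pyridine ring) so that two non-adjacent stereocentres form in one operation; the 2,3,4-substituents block N-bound reduction of the hetero-ring, the fused benzo ring costs much less resonance energy to reduce than the isolated phenyl and PMB rings, delivery of both H2 equivalents to the Ru-bound face without decomplexation gives 5,8-cis, and the chiral pocket distinguishes the two faces through the N1/8-OMe edge versus the 4-OPMB/5-alkyl edge; the closest known reaction type is Ru-catalysed asymmetric carbocycle hydrogenation of 8-substituted quinolines and of quinoxalines.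

**Step 8**
Reactants: **10** tetrahydroquinoline
Product: **11** (5S,8R)-3,8-dimethoxy-4-[(4-methoxybenzyl)oxy]-2-methyl-5-(5-phenylpentyl)-5,6,7,8-tetrahydroquinoline 1-oxide
Conditions: mCPBA (1.3 equiv), NaHCO3, CH2Cl2, 0 °C → rt
Reagents that add atoms: mCPBA, O=C(OO)c1cccc(Cl)c1
Why: Peracid N-oxidation of a 2,6-dialkyl-type pyridine is routine, and the molecule has no alkene, amine or other oxidisable group, so both stereocentres are untouched.

**Step 9**
Reactants: **11** N-oxide
Product: **12** (5S,8R)-1-hydroxy-3,8-dimethoxy-2-methyl-5-(5-phenylpentyl)-5,6,7,8-tetrahydroquinolin-4(1H)-one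
Conditions: TFA/CH2Cl2 (1:4), anisole (5 equiv), 0 °C → rt
Reagents that add atoms: none
Why: Acidolytic PMB cleavage is easy because the protonated N-oxide makes O4 an excellent leaving group; the PMB cation is trapped by anisole, the product tautomerises to the 1-hydroxy-4-pyridone, and the methyl ethers and the C8 ether (next to a pyridinium, so not ionisable) survive.

**Step 10**
Reactants: **12** 1-hydroxy-4-pyridone
Product: **13** Waltherione H, (5S,8R)-1,3,8-trimethoxy-2-methyl-5-(5-phenylpentyl)-5,6,7,8-tetrahydroquinolin-4(1H)-one
Conditions: MeI (1.5 equiv), K2CO3, DMF, 0 °C → rt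
Reagents that add atoms: iodomethane, CI
Why: This is O-alkylation of the hydroxamate-like N–O⁻ (α-effect nucleophile), which keeps the pyridone carbonyl, as in known alkylations of 1-hydroxy-4-pyridones and 1-hydroxy-4-quinolones; K2CO3 is too weak to epimerise C5 or C8.

## Compound list

1 | methyl acetoacetate | CC(=O)CC(=O)OC | starting material
2 | methyl 2-diazo-3-oxobutanoate | CC(=O)C(=[N+]=[N-])C(=O)OC | intermediate
3 | methyl 2-methoxy-3-oxobutanoate | CC(=O)C(OC)C(=O)OC | intermediate
4 | 5-bromo-2-methoxyaniline | COc1ccc(Br)cc1N | starting material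
5 | methyl (E)-3-[(5-bromo-2-methoxyphenyl)amino]-2-methoxybut-2-enoate | COC(=O)/C(OC)=C(C)\Nc1cc(Br)ccc1OC | intermediate
6 | 5-bromo-3,8-dimethoxy-2-methylquinolin-4(1H)-one | COc1c(C)[nH]c2c(OC)ccc(Br)c2c1=O | intermediate
7 | 5-bromo-3,8-dimethoxy-4-[(4-methoxybenzyl)oxy]-2-methylquinoline | COc1c(C)nc2c(OC)ccc(Br)c2c1OCc1ccc(OC)cc1 | intermediate
8 | 5-phenyl-1-pentene | C=CCCCc1ccccc1 | starting material
9 | 3,8-dimethoxy-4-[(4-methoxybenzyl)oxy]-2-methyl-5-(5-phenylpentyl)quinoline | COc1c(C)nc2c(OC)ccc(CCCCCc3ccccc3)c2c1OCc1ccc(OC)cc1 | intermediate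
10 | (5S,8R)-3,8-dimethoxy-4-[(4-methoxybenzyl)oxy]-2-methyl-5-(5-phenylpentyl)-5,6,7,8-tetrahydroquinoline | COc1c(C)nc2c(c1OCc1ccc(OC)cc1)[C@@H](CCCCCc1ccccc1)CC[C@H]2OC | intermediate
11 | (5S,8R)-3,8-dimethoxy-4-[(4-methoxybenzyl)oxy]-2-methyl-5-(5-phenylpentyl)-5,6,7,8-tetrahydroquinoline 1-oxide | COc1c(C)[n+]([O-])c2c(c1OCc1ccc(OC)cc1)[C@@H](CCCCCc1ccccc1)CC[C@H]2OC | intermediate
12 | (5S,8R)-1-hydroxy-3,8-dimethoxy-2-methyl-5-(5-phenylpentyl)-5,6,7,8-tetrahydroquinolin-4(1H)-one | COc1c(C)n(O)c2c(c1=O)[C@@H](CCCCCc1ccccc1)CC[C@H]2OC | intermediate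
13 | Waltherione H, (5S,8R)-1,3,8-trimethoxy-2-methyl-5-(5-phenylpentyl)-5,6,7,8-tetrahydroquinolin-4(1H)-one | COc1c(C)n(OC)c2c(c1=O)[C@@H](CCCCCc1ccccc1)CC[C@H]2OC | target

## Step count and risks

Total steps: 10. Longest linear sequence: 10 (from methyl acetoacetate **1**; 8 from aniline **4**).

Steps most likely to fail:

1. **Step 7 (proposed new asymmetric carbocycle hydrogenation).** The risks are insufficient ee or cis/trans ratio, loss of MeOH from a 7,8-dihydro intermediate, and partial reduction of the pendant arenes. Fallback (known chemistry, stepwise stereocontrol without dearomatisation):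
   - Set C5 by Cu/phosphoramidite-catalysed asymmetric conjugate addition of (5-phenylpentyl)MgBr to cyclohex-2-enone.
   - C-acylate and annulate the 3-methoxy-2-methyl-4-oxypyridine ring onto the resulting 2-acyl-3-alkylcyclohexanone (Camps-type condensation), then O-protect.
   - Oxygenate C8 by N-oxide/Boekelheide acetoxylation, oxidise to the 8-ketone, set C8 by catalyst-controlled Noyori transfer hydrogenation, and O-methylate to rejoin the route at **10**.

2. **Step 4 (thermal Conrad–Limpach closure ortho to bromine).** The risk is low yield or decomposition at 250 °C at the hindered position. Fallback: cyclise the unhindered enamine from 2-methoxyaniline instead, protect O4 as a MOM ether (no brominatable arene), and introduce bromine afterwards with NBS at C5. C5 is para to the 8-OMe and is the established site for 8-methoxyquinolines. Then continue with the Suzuki coupling.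

3. **Step 10 (N–O versus C4–O methylation of the ambident hydroxypyridone).** The risk is formation of the 4-methoxypyridine N-oxide isomer. Fallback: reverse the order. O-methylate N-oxide **11** with MeOTf to the 1-methoxy-4-(PMB-oxy)pyridinium triflate, then cleave the PMB group with TFA/anisole, so the methyl can only sit on the N–O oxygen.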